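## The problem

Target 19 is a depsidone. Ring A (C1–C4, C4a, C11a; methyl on C1, hydroxyl on C3, formyl on C4) and the fully substituted ring B (C5a–C9a) are joined twice on neighbouring carbons. The ether oxygen O5 links C4a to C5a, and the ester C11(=O)–O10 links C11a to C9a; together they form the seven-membered ring C. Ring D, a 2,2-dimethyl-2,3-dihydropyran-4-one, is fused to ring B through the oxygen on C7 and the carbonyl on C8.

There is no stereocentre, so the difficulties are constitutional. The diaryl ether has four ortho substituents, ring B carries four different oxygens, and the ester must sit on the catechol oxygen next to the C9 methyl while the ether sits on the one next to the C6 hydroxyl.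

Several groups are fragile. The aryl lactone opens with nucleophiles and base. A catechol monoester with a free neighbouring phenol transfers its acyl group. The salicylaldehyde unit is sensitive to oxidants and to electron-rich arenes in acid. Ring B is easily halogenated or oxidized.

The feature to exploit is that C4a and C11a are adjacent, and so are the two ring B oxygens O5 and O10. A 1-oxy-3-silyloxy diene on O5 and a but-2-ynoate on O10 are therefore held within reach, and one cycloaddition can form C4a–C11a and C1–C2, closing ring A and ring C together. The ring A substituents map onto these partners: the C3 oxygen is the silyloxy group of the diene, the C1 methyl is the butynoate methyl, and a bromine on diene C2 marks C4 for the formyl group. The hindered ether bond is thus made as a vinyl ether before ring A exists.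

## Retrosynthesis

**Ring D last (19 ⇒ 17 + 18).** The aryl–acyl bond at C8 and the O–C(CH3)2 bond are cut, giving triol 17 and 3,3-dimethylacrylic acid 18. An earlier ring D would put an enolizable ketone into the enol silylation and the cycloaddition. Cutting it last removes five carbons and one ring. The forward reaction must acylate C8, the only free carbon of ring B, and close the C7 oxygen onto the enone, while ring A stays inert because formyl and lactone carbonyl deactivate it.

**Unmasking and the formyl carbon (17 ⇒ 16 ⇒ 15).** Triol 17 comes from 16 by loss of two methyl ethers and one silyl ether in a single Lewis acid step. The formyl C–C bond of 16 is cut to aryl bromide 15. Electrophilic formylation of a free phenol would have to choose between C2, C4 and the electron-rich C8; the bromine fixes the position. The forward reaction must be neutral, because the lactone rules out aryllithium chemistry, so a palladium-catalysed formylation with CO and H2 is asked for.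

**Ring A and ring C together (15 ⇒ 14 ⇒ 13).** Arene 15 is the dehydrogenation product of cyclohexa-1,4-diene 14. In 14 the bonds C4a–C11a and C1–C2 are cut by a retro-Diels–Alder reaction to give diene ynoate 13. Cutting the ester C–O or the ether C–O instead would leave a tetra-ortho-substituted diaryl ether to be made by coupling two arenes. The cycloaddition cut removes ring A entirely and turns both links of ring C into simple O-functionalizations of a catechol. The forward reaction needs the fused regiochemistry, the less stable ester conformer required by a seven-membered lactone, and an adduct that is oxidized before it loses the ring B aryloxide.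

**Diene and ester (13 ⇒ 12 ⇒ 10 + 11).** The silyl enol ether of 13 is formed last from methyl ketone 12, because the diene is the most sensitive compound of the sequence. The ester C–O bond of 12 is cut to phenol 10 and but-2-ynoic acid 11. Acylating after the vinyl ether is in place means that no free phenol ever sits next to the butynoate, so acyl migration between the catechol oxygens is impossible.

**The differentiated catechol (10 ⇒ 8 ⇒ 6 ⇒ 4 + 5).** The phenol oxygen of 10 is introduced by Dakin oxidation of aldehyde 8, so the formyl group serves as a latent hydroxyl that marks the position next to the methyl group. The C–Br bond of 8 is cut to enone 6. Bromination is placed here because the formyl group deactivates ring B against ring bromination. The vinyl C–O bond of 6 is cut to salicylaldehyde 4 and but-3-yn-2-one 5, an oxa-Michael addition.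

**Ring B from a symmetric arene (4 ⇒ 3 ⇒ 1).** Phenol 4 comes from 3 by cleavage of the one methoxy group next to the formyl group, and 3 from 3,4,5-trimethoxytoluene 1 by formylation. The symmetry of 1 makes the two positions ortho to the methyl group equivalent, so both steps are unambiguous.

## Roads not taken

**Alternative 1:** The cut lies in ring D, at the benzylic C–C bond and the O–C(CH3)2 bond. Heating Mannich base A1 would expel its amine to give ortho-quinone methide A2, which would add 2-methylpropene A3 in a hetero-Diels–Alder reaction to give chroman A4.
- Merits: ring D is built early, on a simple arene, under neutral thermal conditions, and the regiochemistry of the pyran is certain. The chosen plan builds ring D last in strong acid on the finished depsidone, and on this point alternative 1 is the safer one.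
- Weak points: A4 is a chroman, so C4 must later be oxidized to the ketone in the presence of two aryl methyl groups and an electron-rich ring. The key step does nothing for ring C: the hindered diaryl ether and the lactone must still be made from the bromide and phenol of A4 and a separately prepared ring A acid, by esterification and Ullmann-type coupling.
- Comparison: the chosen plan accepts a risky last step but directs its key step at the hardest part of the molecule, and it should be shorter.

**Alternative 2:** The cut removes the ring C carbonyl: the aryl–C(=O) and C(=O)–O bonds. Aryl iodide A5, which carries ring A and ring B already linked by the ether, would take up carbon monoxide A6 under Pd(OAc)2, Xantphos and Et3N; the acylpalladium species would be captured by the ring B phenol to give A7, the ring B methyl ether of the target.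
- Merits: the route is convergent, ring D and the formyl group are in place, and only one demethylation follows. Carbonylative lactonization is closer to established practice than the key step chosen here, and this road is the more convergent one.
- Weak points: the difficulty moves into A5. Its tetra-ortho-substituted diaryl ether must be made by coupling two fully substituted arenes, the step that has traditionally limited depsidone syntheses. The iodide is flanked by methyl and aryloxy, and the free ring A phenol could be carbonylated intermolecularly.
- Comparison: the chosen plan sets against the greater convergence that its ether bond is made by conjugate addition of a phenol to an ynone, long before it becomes hindered.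

**Alternative 3:** The cut lies in ring A, at C4–C4a and C1–C11a. Pyrone A8 and aryloxypropiolate A9 would undergo a thermal Diels–Alder reaction across pyrone C3 and C6, followed by decarboxylation, to give benzoate A10.
- Merits: the route is convergent and the pyrone is cheap. Aromatization is spontaneous, needs no oxidant and cannot expel the aryloxide. This is a real advantage over the chosen plan, whose adduct 14 must be oxidized before it eliminates.
- Weak points: A9 is a push–pull ynol ether that is hard to prepare and to handle. The intermolecular cycloaddition of a tetrasubstituted pyrone with a disubstituted alkyne needs high temperature and relies on polarization alone for regiochemistry. Ring C is still open in A10, so acetal removal, hydrolysis of a di-ortho-substituted methyl benzoate and lactonization follow before formylation, demethylation and ring D.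
- Comparison: the chosen plan uses the tether to fix the regiochemistry and closes ring C in the same event, at the price of a more delicate adduct.

Key step: step 8

Remark on the chemistry: 19 has no stereocentre. Adduct 14 is racemic, so its SMILES carries no stereodescriptor. Dibromide 7 is an unassigned mixture of racemic diastereomers.

## Route

Step 1
Reactants: 1 3,4,5-trimethoxytoluene
Product: 3 2,3,4-trimethoxy-6-methylbenzaldehyde, via iminium chloride 2 (not isolated)
Conditions: POCl3, DMF, 0 → 80 °C; then H2O, 60 °C
Reagents that add atoms: N,N-dimethylformamide CN(C)C=O; water O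
Why: Vilsmeier–Haack formylation; the two positions ortho to the methyl group of 1 are equivalent by symmetry and activated by ortho and para methoxy groups, so a single aldehyde should result after hydrolysis of iminium salt 2.

Step 2
Reactants: 3 2,3,4-trimethoxy-6-methylbenzaldehyde
Product: 4 2-hydroxy-3,4-dimethoxy-6-methylbenzaldehyde
Conditions: BCl3 (1.1 equiv), CH2Cl2, −10 °C → rt; then H2O
Reagents that add atoms: none
Why: Chelation-controlled ether cleavage; BCl3 binds the formyl oxygen and the neighbouring methoxy oxygen in a six-membered chelate and chloride removes only that methyl group, so the other two methyl ethers should remain.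

Step 3
Reactants: 4 2-hydroxy-3,4-dimethoxy-6-methylbenzaldehyde; 5 but-3-yn-2-one
Product: 6 (3E)-4-(2-formyl-5,6-dimethoxy-3-methylphenoxy)but-3-en-2-one
Conditions: N-methylmorpholine (0.2 equiv), CH2Cl2, 0 °C → rt
Reagents that add atoms: none
Why: Amine-catalysed oxa-Michael addition of a phenol to a terminal ynone, expected to give the E β-aryloxy enone; the weakly nucleophilic amine at low temperature should not promote aldol closure onto the neighbouring formyl group, and the alkene geometry is reset in step 4.

Step 4
Reactants: 6 (3E)-4-(2-formyl-5,6-dimethoxy-3-methylphenoxy)but-3-en-2-one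
Product: 8 (3Z)-3-bromo-4-(2-formyl-5,6-dimethoxy-3-methylphenoxy)but-3-en-2-one, via dibromo ketone 7 (not isolated)
Conditions: Br2 (1.05 equiv), CH2Cl2, −78 °C; then Et3N (1.5 equiv), −78 → 0 °C
Reagents that add atoms: bromine BrBr
Why: Bromine addition to the β-aryloxy enone followed by E1cB dehydrobromination, in which the labile α-bromo ether bromide leaves; this should give the more stable Z isomer with the aryloxy group trans to the acetyl group, and the formyl-deactivated arene should not be brominated at −78 °C.

Step 5
Reactants: 8 (3Z)-3-bromo-4-(2-formyl-5,6-dimethoxy-3-methylphenoxy)but-3-en-2-one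
Product: 10 (3Z)-3-bromo-4-(2-hydroxy-5,6-dimethoxy-3-methylphenoxy)but-3-en-2-one, via aryl formate 9 (not isolated)
Conditions: mCPBA (1.3 equiv), CH2Cl2, 0 °C → rt; then THF, pH 7 phosphate buffer, rt
Reagents that add atoms: 3-chloroperbenzoic acid OOC(=O)c1cccc(Cl)c1
Why: Dakin oxidation in its peracid form (Baeyer–Villiger aryl migration of a benzaldehyde with a para methoxy group), then hydrolysis of the labile aryl formate 9 at neutral pH so that no phenoxide forms next to the bromo enone; the push–pull alkene and the methyl ketone are poor substrates for the peracid.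

Step 6
Reactants: 10 (3Z)-3-bromo-4-(2-hydroxy-5,6-dimethoxy-3-methylphenoxy)but-3-en-2-one; 11 but-2-ynoic acid
Product: 12 2-{[(1Z)-2-bromo-3-oxobut-1-en-1-yl]oxy}-3,4-dimethoxy-6-methylphenyl but-2-ynoate
Conditions: DCC (1.2 equiv), DMAP (5 mol %), CH2Cl2, −20 → 0 °C
Reagents that add atoms: none
Why: Steglich esterification, a standard route to aryl but-2-ynoates under nearly neutral conditions; the other catechol oxygen is already a vinyl ether, so no acyl migration can occur.

Step 7
Reactants: 12 2-{[(1Z)-2-bromo-3-oxobut-1-en-1-yl]oxy}-3,4-dimethoxy-6-methylphenyl but-2-ynoate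
Product: 13 2-{[(1Z)-2-bromo-3-[(tert-butyldimethylsilyl)oxy]buta-1,3-dien-1-yl]oxy}-3,4-dimethoxy-6-methylphenyl but-2-ynoate
Conditions: TBSOTf (1.2 equiv), Et3N (2 equiv), CH2Cl2, −78 → 0 °C
Reagents that add atoms: tert-butyldimethylsilyl trifluoromethanesulfonate CC(C)(C)[Si](C)(C)OS(=O)(=O)C(F)(F)F
Why: Soft enolization of the methyl ketone with a silyl triflate and an amine (silyl enol ether formation) should give the 2-silyloxy diene; the acetyl methyl is the most acidic position and the vinyl ether geometry is not touched.

Step 8
Reactants: 13 2-{[(1Z)-2-bromo-3-[(tert-butyldimethylsilyl)oxy]buta-1,3-dien-1-yl]oxy}-3,4-dimethoxy-6-methylphenyl but-2-ynoate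
Product: 14 rac-4-bromo-3-[(tert-butyldimethylsilyl)oxy]-6,7-dimethoxy-1,9-dimethyl-2,4a-dihydro-11H-dibenzo[b,e][1,4]dioxepin-11-one
Conditions: toluene (0.01 M), 2,6-di-tert-butyl-4-methylpyridine (0.2 equiv), BHT (cat.), 130 °C, sealed tube; cooled solution carried on as such
Reagents that add atoms: none
Why: Thermal intramolecular Diels–Alder reaction of normal electron demand between the 1-aryloxy-3-silyloxy diene and the tethered alkynoate, concerted but asynchronous: the nucleophilic CH2 terminus of the diene bonds to the methyl-bearing β-carbon of the ynoate (C2–C1) and the aryloxy-bearing terminus to the α-carbon (C4a–C11a). The closest known reaction type is the intramolecular cycloaddition of 1-alkoxy-3-silyloxy dienes with ester-tethered alkynoates, whose cyclohexa-1,4-diene adducts are then aromatized by oxidation. Ring A closes as a six-membered carbocycle by the (4+2) event itself; ring C closes as the seven-membered tether ring of a type 1 intramolecular cycloaddition, the five-atom tether running from diene C1 through the ortho-phenylene of ring B to the ynoate carbonyl. The new stereocentre at C4a forms racemic because nothing in 13 is chiral, and no control is needed since step 9 removes it. The step needs regioselectivity, which the short tether enforces (only the fused mode is within reach) and the matched polarization of diene and ynoate supports; it also needs the Z vinyl ether of 13, which puts the tether on the outside of the s-cis diene, while the 2-bromo and 3-silyloxy groups favour that conformer. Finally the adduct must survive: 14 is a vinylogous silyl acetal that can lose the ring B aryloxide, so the reaction is run dilute in a non-polar solvent with a hindered pyridine as acid scavenger and the solution is oxidized at once in step 9.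

Step 9
Reactants: 14 rac-4-bromo-3-[(tert-butyldimethylsilyl)oxy]-6,7-dimethoxy-1,9-dimethyl-2,4a-dihydro-11H-dibenzo[b,e][1,4]dioxepin-11-one
Product: 15 4-bromo-3-[(tert-butyldimethylsilyl)oxy]-6,7-dimethoxy-1,9-dimethyl-11H-dibenzo[b,e][1,4]dioxepin-11-one
Conditions: DDQ (1.2 equiv), toluene, 0 °C → rt; filtration through basic alumina
Reagents that add atoms: none
Why: DDQ dehydrogenation of a cyclohexa-1,4-diene: hydride abstraction from the doubly allylic CH2 gives a silyloxy-stabilized cyclohexadienyl cation that loses the proton at C4a, which erases the stereocentre; this should outrun loss of the aryloxide because the medium is non-polar and the reduced quinone precipitates.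

Step 10
Reactants: 15 4-bromo-3-[(tert-butyldimethylsilyl)oxy]-6,7-dimethoxy-1,9-dimethyl-11H-dibenzo[b,e][1,4]dioxepin-11-one
Product: 16 3-[(tert-butyldimethylsilyl)oxy]-6,7-dimethoxy-1,9-dimethyl-11-oxo-11H-dibenzo[b,e][1,4]dioxepine-4-carbaldehyde
Conditions: Pd(OAc)2 (5 mol %), di(1-adamantyl)-n-butylphosphine (15 mol %), TMEDA (1 equiv), CO/H2 (1:1, 5 bar), toluene, 100 °C
Reagents that add atoms: carbon monoxide [C-]#[O+]
Why: Palladium-catalysed reductive carbonylation (formylation) of an aryl bromide with synthesis gas: oxidative addition to zerovalent palladium, CO insertion and hydrogenolysis of the acylpalladium bond with the amine as base; the bulky electron-rich phosphine is chosen for the di-ortho-substituted bromide, and the neutral conditions spare the lactone and the silyl ether.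

Step 11
Reactants: 16 3-[(tert-butyldimethylsilyl)oxy]-6,7-dimethoxy-1,9-dimethyl-11-oxo-11H-dibenzo[b,e][1,4]dioxepine-4-carbaldehyde
Product: 17 3,6,7-trihydroxy-1,9-dimethyl-11-oxo-11H-dibenzo[b,e][1,4]dioxepine-4-carbaldehyde
Conditions: BBr3 (6 equiv), CH2Cl2, −78 → 0 °C; then H2O
Reagents that add atoms: none
Why: Lewis acid ether cleavage: BBr3 should cleave both aryl methyl ethers, and the aryl silyl ether ortho to the formyl group is expected to fall through the boron chelate and the HBr set free on quench; aryl esters and aryl aldehydes generally survive at or below 0 °C.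

Step 12
Reactants: 17 3,6,7-trihydroxy-1,9-dimethyl-11-oxo-11H-dibenzo[b,e][1,4]dioxepine-4-carbaldehyde; 18 3,3-dimethylacrylic acid
Product: 19 target depsidone: 3,6-dihydroxy-1,9-dimethyl-11-oxo-11H-dibenzo[b,e][1,4]dioxepine-4-carbaldehyde carrying a 2,2-dimethyl-2,3-dihydropyran-4-one ring fused at C7 (ring oxygen) and C8 (carbonyl)
Conditions: P2O5 in MeSO3H (1:10 w/w), 60 °C
Reagents that add atoms: none
Why: Friedel–Crafts acylation by the activated acid at C8, the only free ring B position and ortho to the C7 hydroxyl, followed by acid-catalysed oxa-Michael closure of the C7 oxygen onto the β,β-dimethyl enone; this is the standard chromanone annulation of phenols with 3,3-dimethylacrylic acid, and ring A is deactivated by the formyl group and the lactone carbonyl.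

## Compound list

1 | 3,4,5-trimethoxytoluene | COc1cc(C)cc(OC)c1OC | starting material
2 | N-[(2,3,4-trimethoxy-6-methylphenyl)methylidene]-N-methylmethanaminium chloride | C[N+](C)=Cc1c(C)cc(OC)c(OC)c1OC.[Cl-] | intermediate
3 | 2,3,4-trimethoxy-6-methylbenzaldehyde | COc1cc(C)c(C=O)c(OC)c1OC | intermediate
4 | 2-hydroxy-3,4-dimethoxy-6-methylbenzaldehyde | COc1cc(C)c(C=O)c(O)c1OC | intermediate
5 | but-3-yn-2-one | CC(=O)C#C | starting material
6 | (3E)-4-(2-formyl-5,6-dimethoxy-3-methylphenoxy)but-3-en-2-one | CC(=O)/C=C/Oc1c(OC)c(OC)cc(C)c1C=O | intermediate
7 | 3,4-dibromo-4-(2-formyl-5,6-dimethoxy-3-methylphenoxy)butan-2-one (unassigned mixture of racemic diastereomers) | CC(=O)C(Br)C(Br)Oc1c(OC)c(OC)cc(C)c1C=O | intermediate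
8 | (3Z)-3-bromo-4-(2-formyl-5,6-dimethoxy-3-methylphenoxy)but-3-en-2-one | CC(=O)/C(Br)=C/Oc1c(OC)c(OC)cc(C)c1C=O | intermediate
9 | 2-{[(1Z)-2-bromo-3-oxobut-1-en-1-yl]oxy}-3,4-dimethoxy-6-methylphenyl formate | CC(=O)/C(Br)=C/Oc1c(OC)c(OC)cc(C)c1OC=O | intermediate
10 | (3Z)-3-bromo-4-(2-hydroxy-5,6-dimethoxy-3-methylphenoxy)but-3-en-2-one | CC(=O)/C(Br)=C/Oc1c(OC)c(OC)cc(C)c1O | intermediate
11 | but-2-ynoic acid | CC#CC(=O)O | starting material
12 | 2-{[(1Z)-2-bromo-3-oxobut-1-en-1-yl]oxy}-3,4-dimethoxy-6-methylphenyl but-2-ynoate | CC#CC(=O)Oc1c(C)cc(OC)c(OC)c1O/C=C(\Br)C(C)=O | intermediate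
13 | 2-{[(1Z)-2-bromo-3-[(tert-butyldimethylsilyl)oxy]buta-1,3-dien-1-yl]oxy}-3,4-dimethoxy-6-methylphenyl but-2-ynoate | CC#CC(=O)Oc1c(C)cc(OC)c(OC)c1O/C=C(\Br)C(=C)O[Si](C)(C)C(C)(C)C | intermediate
14 | rac-4-bromo-3-[(tert-butyldimethylsilyl)oxy]-6,7-dimethoxy-1,9-dimethyl-2,4a-dihydro-11H-dibenzo[b,e][1,4]dioxepin-11-one | CC1=C2C(=O)Oc3c(C)cc(OC)c(OC)c3OC2C(Br)=C(O[Si](C)(C)C(C)(C)C)C1 | intermediate
15 | 4-bromo-3-[(tert-butyldimethylsilyl)oxy]-6,7-dimethoxy-1,9-dimethyl-11H-dibenzo[b,e][1,4]dioxepin-11-one | Cc1cc(O[Si](C)(C)C(C)(C)C)c(Br)c2Oc3c(OC)c(OC)cc(C)c3OC(=O)c12 | intermediate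
16 | 3-[(tert-butyldimethylsilyl)oxy]-6,7-dimethoxy-1,9-dimethyl-11-oxo-11H-dibenzo[b,e][1,4]dioxepine-4-carbaldehyde | Cc1cc(O[Si](C)(C)C(C)(C)C)c(C=O)c2Oc3c(OC)c(OC)cc(C)c3OC(=O)c12 | intermediate
17 | 3,6,7-trihydroxy-1,9-dimethyl-11-oxo-11H-dibenzo[b,e][1,4]dioxepine-4-carbaldehyde | Cc1cc(O)c(C=O)c2Oc3c(O)c(O)cc(C)c3OC(=O)c12 | intermediate
18 | 3,3-dimethylacrylic acid | CC(C)=CC(=O)O | starting material
19 | target depsidone (CNP0271978.0) | Cc1cc(O)c(C=O)c2c1C(=O)Oc1c(C)c3c(c(O)c1O2)OC(C)(C)CC3=O | target

## Step count and risks

Total step count: 12. Longest linear sequence: 12 steps (1 to 19); 5, 11 and 18 enter as purchased reagents.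

**Step 8 (key step).** The cycloaddition may be too slow, because the aryl ester must rotate into its less stable conformer before a seven-membered lactone can form. At the temperature then needed, the adduct may ionize at C4a and lose the ring B aryloxide, which aromatizes ring A without ring C.
Fallback, from 10 back to 15: the cycloaddition is run intermolecularly and ring C is closed afterwards.
- Phenol 10 is silylated twice with TBSOTf and Et3N to the bis-silyl diene F1.
- Acid 11 is converted with pentafluorophenol and DCC into pentafluorophenyl but-2-ynoate F2.
- Heating F1 with F2 in toluene should give the cyclohexa-1,4-diene adduct F3, with regiochemistry now set by polarization alone.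
- DDQ aromatizes F3 to the pentafluorophenyl benzoate F4.
- TBAF buffered with AcOH removes both silyl groups, and the ring B phenoxide displaces pentafluorophenoxide to close the lactone, giving the bromo hydroxy depsidone F5.
- TBSCl and imidazole return F5 to 15.

**Step 5 (with step 6).** Once the phenol next to the bromo enone is free, traces of base, including the DMAP of step 6, may trigger conjugate addition of the phenoxide to the vinyl ether carbon. That leads to ring closure to a 1,3-benzodioxole, or to transfer of the bromo-oxobutenyl group to the other catechol oxygen, and so to loss of the positional assignment.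
Fallback, from 9 back to 13: the phenol is released only after the enone has become the diene.
- Formate 9 is isolated without hydrolysis and silylated with TBSOTf and Et3N to the formate diene F6.
- n-Propylamine at 0 °C removes the formyl group to give the phenol diene F7, which has no acceptor next to the phenol.
- F7 is acylated with 11 that has been pre-activated with DCC, in the presence of DMAP and Et3N, to give 13.

**Step 10.** Oxidative addition at a bromide flanked by two oxygen substituents may be slow, and hydride transfer to the arylpalladium species may outrun CO insertion, so that the bromine is replaced by hydrogen.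
Fallback, from 15 back to 16: the formyl carbon is introduced as an alkene. Stille coupling of 15 with tributyl(vinyl)stannane and Pd(PPh3)4 in toluene at 100 °C should give the vinyl depsidone F8. Lemieux–Johnson cleavage (OsO4 cat., NaIO4, 2,6-lutidine, dioxane–water) then gives 16.

**Step 12.** In the strong protic acid the lactone may be opened, the formyl group may alkylate the electron-rich ring B of a second molecule, and acylation at the crowded C8 may be slow.
Fallback, from 16 back to 19: ring D is built on the methyl ether under aprotic Lewis acid conditions and the demethylation becomes the last step.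
- Friedel–Crafts acylation of 16 with commercial 3-methylbut-2-enoyl chloride and AlCl3 in CH2Cl2 (0 °C → rt) should acylate C8.
- The same Lewis acid should remove the C7 methyl group through the ketone chelate, close the pyranone by oxa-Michael addition, and cleave the silyl ether next to the formyl group, giving the chromanone methyl ether F9.
- BBr3 in CH2Cl2 at −78 → 0 °C removes the remaining C6 methyl group to give 19.

## Further compounds

F1 | step 8 | tert-butyl{2-[(1Z)-2-bromo-3-[(tert-butyldimethylsilyl)oxy]buta-1,3-dien-1-yl]oxy-3,4-dimethoxy-6-methylphenoxy}dimethylsilane | C=C(O[Si](C)(C)C(C)(C)C)/C(Br)=C/Oc1c(OC)c(OC)cc(C)c1O[Si](C)(C)C(C)(C)C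
F2 | step 8 | pentafluorophenyl but-2-ynoate | CC#CC(=O)Oc1c(F)c(F)c(F)c(F)c1F
F3 | step 8 | rac-pentafluorophenyl 5-bromo-4-[(tert-butyldimethylsilyl)oxy]-6-{2-[(tert-butyldimethylsilyl)oxy]-5,6-dimethoxy-3-methylphenoxy}-2-methylcyclohexa-1,4-diene-1-carboxylate | CC1=C(C(=O)Oc2c(F)c(F)c(F)c(F)c2F)C(Oc2c(OC)c(OC)cc(C)c2O[Si](C)(C)C(C)(C)C)C(Br)=C(O[Si](C)(C)C(C)(C)C)C1
F4 | step 8 | pentafluorophenyl 3-bromo-4-[(tert-butyldimethylsilyl)oxy]-2-{2-[(tert-butyldimethylsilyl)oxy]-5,6-dimethoxy-3-methylphenoxy}-6-methylbenzoate | Cc1cc(O[Si](C)(C)C(C)(C)C)c(Br)c(Oc2c(OC)c(OC)cc(C)c2O[Si](C)(C)C(C)(C)C)c1C(=O)Oc1c(F)c(F)c(F)c(F)c1F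
F5 | step 8 | 4-bromo-3-hydroxy-6,7-dimethoxy-1,9-dimethyl-11H-dibenzo[b,e][1,4]dioxepin-11-one | Cc1cc(O)c(Br)c2Oc3c(OC)c(OC)cc(C)c3OC(=O)c12
F6 | step 5 | 2-{[(1Z)-2-bromo-3-[(tert-butyldimethylsilyl)oxy]buta-1,3-dien-1-yl]oxy}-3,4-dimethoxy-6-methylphenyl formate | C=C(O[Si](C)(C)C(C)(C)C)/C(Br)=C/Oc1c(OC)c(OC)cc(C)c1OC=O
F7 | step 5 | 2-{[(1Z)-2-bromo-3-[(tert-butyldimethylsilyl)oxy]buta-1,3-dien-1-yl]oxy}-3,4-dimethoxy-6-methylphenol | C=C(O[Si](C)(C)C(C)(C)C)/C(Br)=C/Oc1c(OC)c(OC)cc(C)c1O
F8 | step 10 | 3-[(tert-butyldimethylsilyl)oxy]-4-ethenyl-6,7-dimethoxy-1,9-dimethyl-11H-dibenzo[b,e][1,4]dioxepin-11-one | Cc1cc(O[Si](C)(C)C(C)(C)C)c(C=C)c2Oc3c(OC)c(OC)cc(C)c3OC(=O)c12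
F9 | step 12 | 6-O-methyl ether of the target (3-hydroxy-6-methoxy depsidone aldehyde with ring D in place) | Cc1cc(O)c(C=O)c2Oc3c(OC)c4OC(C)(C)CC(=O)c4c(C)c3OC(=O)c12
A1 | alternative 1 | 2-bromo-5-[(dimethylamino)methyl]-3-methoxy-6-methylbenzene-1,4-diol | CN(C)Cc1c(C)c(O)c(Br)c(OC)c1O
A2 | alternative 1 | 3-bromo-4-hydroxy-2-methoxy-5-methyl-6-methylidenecyclohexa-2,4-dien-1-one | C=C1C(=O)C(OC)=C(Br)C(O)=C1C
A3 | alternative 1 | 2-methylpropene | CC(C)=C
A4 | alternative 1 | 7-bromo-6-hydroxy-8-methoxy-2,2,5-trimethylchroman | Cc1c(O)c(Br)c(OC)c2c1CCC(C)(C)O2
A5 | alternative 2 | 7-(2-formyl-3-hydroxy-6-iodo-5-methylphenoxy)-6-hydroxy-8-methoxy-2,2,5-trimethylchroman-4-one | Cc1cc(O)c(C=O)c(Oc2c(OC)c3OC(C)(C)CC(=O)c3c(C)c2O)c1I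
A6 | alternative 2 | carbon monoxide | [C-]#[O+]
A7 | alternative 2 | ring B methyl ether of the target | Cc1cc(O)c(C=O)c2c1C(=O)Oc1c(C)c3c(c(OC)c1O2)OC(C)(C)CC3=O
A8 | alternative 3 | 3-bromo-4-methoxy-6-methyl-2H-pyran-2-one | COc1cc(C)oc(=O)c1Br
A9 | alternative 3 | methyl 3-[2,3-dimethoxy-6-(methoxymethoxy)-5-methylphenoxy]prop-2-ynoate | COC(=O)C#COc1c(OCOC)c(C)cc(OC)c1OC
A10 | alternative 3 | methyl 3-bromo-2-[2,3-dimethoxy-6-(methoxymethoxy)-5-methylphenoxy]-4-methoxy-6-methylbenzoate | COC(=O)c1c(C)cc(OC)c(Br)c1Oc1c(OCOC)c(C)cc(OC)c1OC
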